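The ratio that runs through these flasks is the rate at which leaving ligand takes starting complex to side product, over the rate at which incoming ligand takes it to the complex with one exchanged.

| setting | summer | spring |
|---|---|---|
| starting complex | 1.4 M | 1.4 M |
| incoming ligand | 1.40 M | 1.40 M |
| leaving ligand | 1.00 M | 0.700 M |
| time | 30 h | 30 h |

    starting complex + incoming ligand → leaving ligand + complex with one exchanged (k1 = 0.0045 L mol⁻¹ h⁻¹)
    complex with one exchanged + incoming ligand → leaving ligand + complex with two exchanged (k2 = 0.0011 L mol⁻¹ h⁻¹)
    complex with two exchanged + incoming ligand → leaving ligand + complex with three exchanged (k3 = 0.0082 L mol⁻¹ h⁻¹)
    complex with three exchanged + incoming ligand → leaving ligand + complex with four exchanged (k4 = 0.0033 L mol⁻¹ h⁻¹)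
    leaving ligand + starting complex → side product (k5 = 0.042 L mol⁻¹ h⁻¹)
    complex with four exchanged → over-reaction product (k6 = 0.0043 h⁻¹)

1. which of these there is most of at the end, counted by the starting complex in it, summer (side product / complex with one exchanged / complex with two exchanged / starting complex)
2. which of these there is most of at the end, counted by the starting complex in it, spring (side product / complex with one exchanged / complex with two exchanged / starting complex)
3. how much there is at the end of the one of these that leads, in percent of the starting complex charged: summer
4. how much there is at the end of the one of these that leads, in percent of the starting complex charged: spring

Starting complex stands in both rates and cancels, so this selectivity factor is 4.7 at the charge in spring and 6.67 in summer, with the side reaction ahead in both flasks. The side reaction spends leaving ligand, while each exchange returns one, so the ratio falls towards one. It reaches one at the balance level 0.150 M: the charged incoming ligand times the first exchange's constant, over the side reaction's constant, where leaving ligand is spent as fast as it returns. The complex with one exchanged passes on slowly, with a spring half-life of 19 d by the second exchange alone, so this reckoning counts exchanged material there.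

With leaving ligand held fixed, starting complex decays in a pseudo-first-order way, which gives two extreme flasks. Held at its charge, starting complex ends at 34.3% in spring and 23.5% in summer; held at the balance level, it ends at 68.5% in either. Real leaving ligand starts at the first level and falls towards the second, so the real flask lies between. The spring half-life of leaving ligand by the side reaction alone, 12 h at the charge, is shorter than the time, but that clock slows as starting complex goes, so this reckoning takes the mean of the two levels:

Summer: loss constant 0.0305 h⁻¹, starting complex 40.1%, complex with one exchanged 12.4%, side product 47.5%; leader side product.

Spring: loss constant 0.0241 h⁻¹, complex with one exchanged 13.4%, side product 38.1%, starting complex 48.5%; leader starting complex.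

The forecast names the same leaders, side product in summer at 51.5% (49.5% to 53.5%) and starting complex in spring at 48% (46% to 50%), on a clock by which “Leaving ligand then relaxes”. Its summer figure stands above this reckoning's.

In summer the simulation ends with side product leading at 51.2%. In spring it ends with starting complex leading at 47.8%. Spring's leaving ligand ends at 0.311 M, still above the balance level, so the side reaction remains ahead of the first exchange there. The neighbour of spring charged with 0.42 M of leaving ligand starts nearer that level. The same mean gives it a loss constant of 0.0183 h⁻¹, hence starting complex 57.8% and side product 27.6%. That flask ends with 58.4% starting complex and 28.3% side product.

The numbers stand for no real mixture, and the outcome is calculated.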